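The upper C ring is read as a 1,2-cis C-aryl glycoside: the C2–C1′ bond to ring B and the C3–O bond are cis to each other and trans to the C4–C8 bond to the lower A ring (ring D). Both bonds are therefore made at once from a 4-aryl-4H-chromene whose C2=C3 enol ether is epoxidised anti to the C4 aryl group and opened at C2, with retention, by an arylzinc that carries ring B and the bridging gallate. C2 and C3 are thereby set from C4 in a single operation. The chromene holds the silylated, benzylated lower epigallocatechin unit at C4; galloylation, fluoride unmasking, macrolactonisation and hydrogenolysis then finish the target.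

Key step: step 20

Assumption: the target is taken exactly as its SMILES (upper unit 2R,3R,4R; lower unit 2R,3R; 4→8 link; gallate ether at C2′ of the upper B ring).

Design notes:
- The stereodescriptors of chromene 14, zinc reagent 28 and coupling product 30 were checked against the target and need no correction.
- The B-ring halogen is put on the free phenol (ortho-iodination) before the diaryl ether is made. Halogenation of the finished ether would be steered by the benzyloxy groups to C6′, not C1′.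
- The diaryl ether is closed by a Cu(II) Chan–Lam coupling, which leaves the C–I bond intact.
- Iodide replaces bromide so that a low-temperature I/Mg exchange tolerates the ester.
- A 2-(trimethylsilyl)ethyl (TMSE) ester replaces an allyl ester, so one fluoride treatment frees the acid and the lower 3-OH together.

Abbreviations:
- Bn = benzyl; TBS = tert-butyldimethylsilyl.
- LU = (2R,3R)-5,7-bis(benzyloxy)-3-(TBS-oxy)-2-[3,4,5-tris(benzyloxy)phenyl]chroman-8-yl.
- ArBG = 3,4,5-tris(benzyloxy)-2-{2,3-bis(benzyloxy)-5-[(2-(trimethylsilyl)ethoxy)carbonyl]phenoxy}phenyl.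

Step 1
Reactants: 1 (−)-epigallocatechin
Product: 2 (2R,3R)-5,7-bis(benzyloxy)-2-[3,4,5-tris(benzyloxy)phenyl]chroman-3-ol
Conditions: BnBr, K2CO3, DMF, 0 °C → rt
Reagents that add atoms: benzyl bromide, BrCc1ccccc1
Why: Williamson O-alkylation of the five phenols under carbonate conditions, which do not deprotonate the secondary 3-OH and leave C2 and C3 untouched.

Step 2
Reactants: 2 penta-O-benzyl epigallocatechin
Product: 3 (2R,3R)-3-O-TBS ether of 2
Conditions: TBSOTf, 2,6-lutidine, CH2Cl2, 0 °C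
Reagents that add atoms: tert-butyldimethylsilyl triflate, CC(C)(C)[Si](C)(C)OS(=O)(=O)C(F)(F)F
Why: Silylation with the triflate overcomes the hindered axial 3-OH and gives an ether that survives organolithium, hydride and organozinc steps.

Step 3
Reactants: 3 3-O-TBS penta-O-benzyl epigallocatechin
Product: 4 8-bromo derivative of 3 (2R,3R)
Conditions: NBS, CH2Cl2, −78 → 0 °C
Reagents that add atoms: N-bromosuccinimide, O=C1CCC(=O)N1Br
Why: Electrophilic aromatic bromination of the phloroglucinol-type A ring, which in 3-O-silylated 5,7-dialkoxyflavans takes place at C8.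

Step 4
Reactants: 4 8-bromide
Product: 7 (2R,3R)-8-borono derivative of 3 (LU–B(OH)2), via 8-lithio species 5 (not isolated), via lithium trimethoxyborate 6 (not isolated)
Conditions: n-BuLi, THF, −78 °C; B(OMe)3, −78 → 0 °C; 1 M HCl, 0 °C
Reagents that add atoms: trimethyl borate, COB(OC)OC; water, O
Why: Bromine–lithium exchange is faster than any deprotonation at −78 °C, the aryllithium is trapped as the borate and mild hydrolysis gives the boronic acid.

Step 5
Reactants: 8 phloroglucinol; 9 ethyl propiolate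
Product: 10 5,7-dihydroxycoumarin
Conditions: ZnCl2, 100 °C
Reagents that add atoms: none
Why: Pechmann-type condensation (C-attack of the symmetrical triphenol on the zinc-activated alkynoate, then lactonisation of the Z-cinnamate), with no regiochemical ambiguity.

Step 6
Reactants: 10 5,7-dihydroxycoumarin
Product: 11 5,7-bis(benzyloxy)coumarin
Conditions: BnBr, K2CO3, acetone, reflux
Reagents that add atoms: benzyl bromide, BrCc1ccccc1
Why: Williamson O-alkylation of both phenols.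

Step 7
Reactants: 7 lower-unit 8-boronic acid; 11 5,7-bis(benzyloxy)coumarin
Product: 12 (4R)-5,7-bis(benzyloxy)-4-LU-chroman-2-one
Conditions: Rh(acac)(C2H4)2 (cat.), (S)-SEGPHOS (cat.), 11 in excess, dioxane/H2O 10:1, 60 °C
Reagents that add atoms: none
Why: Hayashi–Miyaura rhodium-catalysed asymmetric 1,4-addition of an arylboronic acid to a coumarin, in which the aryl–rhodium species adds across C3=C4 on the face chosen by the ligand; (S)-SEGPHOS is the enantiomer expected, by analogy with simple coumarins, to give 4R, and this must be confirmed.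

Step 8
Reactants: 12 (4R)-lactone
Product: 13 (4R)-5,7-bis(benzyloxy)-4-LU-chroman-2-ol (C2 epimers)
Conditions: DIBAL-H, toluene/CH2Cl2, −78 °C; Rochelle salt
Reagents that add atoms: none
Why: Partial reduction of a dihydrocoumarin, whose tetrahedral aluminate is stable at −78 °C and gives the lactol on work-up.

Step 9
Reactants: 13 lactol
Product: 14 (4R)-5,7-bis(benzyloxy)-4-LU-4H-chromene
Conditions: PPTS (cat.), toluene, 4 Å MS, 80 °C
Reagents that add atoms: none
Why: Acid-catalysed dehydration through the O1-stabilised oxocarbenium ion, which can only lose H3, so the C2=C3 enol ether forms and C4 is not touched.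

Step 10
Reactants: 15 2,3,4-trihydroxybenzaldehyde
Product: 16 2,3,4-tris(benzyloxy)benzaldehyde
Conditions: BnBr, K2CO3, DMF, 60 °C
Reagents that add atoms: benzyl bromide, BrCc1ccccc1
Why: Williamson O-alkylation, with warming so that the hydrogen-bonded 2-OH also reacts.

Step 11
Reactants: 16 2,3,4-tris(benzyloxy)benzaldehyde
Product: 18 2,3,4-tris(benzyloxy)phenol, via aryl formate 17 (not isolated)
Conditions: mCPBA, CH2Cl2, rt; then K2CO3, MeOH, rt
Reagents that add atoms: 3-chloroperbenzoic acid, OOC(=O)c1cccc(Cl)c1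
Why: Dakin-type Baeyer–Villiger oxidation, in which the electron-rich aryl group migrates to oxygen and the formate is removed by methanolysis.

Step 12
Reactants: 18 2,3,4-tris(benzyloxy)phenol
Product: 19 2,3,4-tris(benzyloxy)-6-iodophenol
Conditions: I2, morpholine, CH2Cl2, 0 °C → rt
Reagents that add atoms: iodine, II
Why: Phenol-directed electrophilic iodination under amine conditions goes to C6, the only free position ortho or para to the hydroxyl, which is the future C1′ of ring B.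

Step 13
Reactants: 20 5-bromovanillin
Product: 21 3-bromo-4,5-dihydroxybenzaldehyde
Conditions: AlCl3, pyridine, CH2Cl2, reflux; aq. HCl
Reagents that add atoms: none
Why: Chelation-assisted demethylation of the methyl ether next to the free phenol by the aluminium chloride–pyridine system.

Step 14
Reactants: 21 3-bromo-4,5-dihydroxybenzaldehyde
Product: 22 3,4-bis(benzyloxy)-5-bromobenzaldehyde
Conditions: BnBr, K2CO3, DMF, rt
Reagents that add atoms: benzyl bromide, BrCc1ccccc1
Why: Williamson O-alkylation of the catechol.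

Step 15
Reactants: 22 3,4-bis(benzyloxy)-5-bromobenzaldehyde
Product: 23 3,4-bis(benzyloxy)-5-bromobenzoic acid
Conditions: NaClO2, NaH2PO4, 2-methyl-2-butene, t-BuOH/H2O, rt
Reagents that add atoms: sodium chlorite, [Na+].[O-]Cl=O
Why: Pinnick oxidation converts the aldehyde to the acid without touching benzyl ethers or the aryl bromide.

Step 16
Reactants: 23 3,4-bis(benzyloxy)-5-bromobenzoic acid
Product: 24 2-(trimethylsilyl)ethyl 3,4-bis(benzyloxy)-5-bromobenzoate
Conditions: 2-(trimethylsilyl)ethanol, EDC·HCl, DMAP, CH2Cl2, rt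
Reagents that add atoms: 2-(trimethylsilyl)ethanol, C[Si](C)(C)CCO
Why: Steglich esterification installs an ester that is inert to palladium, copper and organozinc chemistry and is later removed by fluoride.

Step 17
Reactants: 24 TMSE bromobenzoate
Product: 25 2-(trimethylsilyl)ethyl 3,4-bis(benzyloxy)-5-boronobenzoate
Conditions: B2(OH)4, XPhos Pd G2 (cat.), XPhos, KOAc, EtOH, 80 °C
Reagents that add atoms: tetrahydroxydiboron, OB(O)B(O)O
Why: Miyaura-type palladium-catalysed borylation of an aryl bromide with tetrahydroxydiboron gives the boronic acid directly and tolerates the ester.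

Step 18
Reactants: 19 2,3,4-tris(benzyloxy)-6-iodophenol; 25 arylboronic acid
Product: 26 2-(trimethylsilyl)ethyl 3,4-bis(benzyloxy)-5-[2,3,4-tris(benzyloxy)-6-iodophenoxy]benzoate
Conditions: Cu(OAc)2 (0.3 equiv), pyridine, 4 Å MS, CH2Cl2, O2 (1 atm), rt
Reagents that add atoms: none
Why: Chan–Lam oxidative C–O coupling of a phenol with an arylboronic acid runs at room temperature through Cu(II)/Cu(III) and does not insert into the C–I bond.

Step 19
Reactants: 26 aryl iodide
Product: 28 ArBG–ZnBr (arylzinc bromide; used as a titrated solution), via arylmagnesium chloride 27 (not isolated)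
Conditions: i-PrMgCl·LiCl, THF, −30 °C; ZnBr2, −30 → 0 °C
Reagents that add atoms: zinc bromide, Br[Zn]Br
Why: Iodine–magnesium exchange with the turbo-Grignard reagent is accelerated by the ortho aryloxy group and is faster than addition to the ester at −30 °C, and transmetalation gives the Lewis-acidic arylzinc.

Step 20
Reactants: 14 (4R)-4-aryl-4H-chromene; 28 arylzinc bromide
Product: 30 (2R,3R,4R)-5,7-bis(benzyloxy)-2-ArBG-4-LU-chroman-3-ol, via 2,3-epoxide 29 (not isolated)
Conditions: DMDO (acetone), CH2Cl2, −78 → −30 °C; volatiles removed cold; 28 (1.5–2 equiv), toluene/THF, −78 → 0 °C; H2O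
Reagents that add atoms: dimethyldioxirane, CC1(C)OO1
Why: Proposed new method: DMDO transfers oxygen in a concerted step to the electron-rich C2=C3 enol ether of 14 on the face away from the quasi-axial C4 aryl group (held axial by peri strain with the 5-benzyloxy group) to give the labile (2S,3R,4R)-oxide 29, whose oxygen then binds the zinc of 28, so that C2–O ionises to an O1-stabilised oxocarbenium/zinc alkoxide pair and the aryl group passes from zinc to C2 within that pair, on the face of O3 (retention at C2). The closest known reaction type is the syn (1,2-cis) C-arylation of 1,2-anhydro sugars by arylzinc or arylaluminium reagents, which has not been shown on a benzo-fused 4H-chromene 2,3-oxide. No ring is closed in the product, since the transient oxirane, formed by concerted [2+1] oxygen transfer, is opened again in the same flask. C3 (R) is set by the face of epoxidation, that is by substrate control from C4, and C2 (R) by internal aryl delivery from the O3-bound zinc, a face that is also remote from the C4 aryl group, so steric and directing effects agree. The step needs anti epoxidation, syn opening and attack at the acetal carbon C2; these are secured by the bulky C4 substituent, by the tight ion pair in a toluene-rich medium with no added halide Lewis acid, and by the oxocarbenium character of C2.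

Step 21
Reactants: 30 upper flavan-3-ol; 31 3,4,5-tris(benzyloxy)benzoic acid
Product: 32 3-O-[3,4,5-tris(benzyloxy)benzoyl] ester of 30 (2R,3R,4R)
Conditions: EDC·HCl, DMAP, CH2Cl2, rt
Reagents that add atoms: none
Why: Steglich esterification through the acylpyridinium ion acylates the hindered 3-OH with retention, and the lower 3-OTBS and the TMSE ester stay masked.

Step 22
Reactants: 32 galloylated dimer
Product: 33 seco acid (lower 3-OH free, bridging gallate CO2H free)
Conditions: TBAF, THF, 0 °C → rt; 0.5 M HCl work-up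
Reagents that add atoms: none
Why: Fluoride cleaves the TBS ether and fragments the TMSE ester (attack at silicon, loss of ethene) in one operation, while the aryl ester of the upper unit and the benzyl ethers are inert.

Step 23
Reactants: 33 seco acid
Product: 35 pentadeca-O-benzyl macrolactone (16-membered ring), via mixed anhydride 34 (not isolated)
Conditions: 2,4,6-trichlorobenzoyl chloride, Et3N, THF, rt; slow addition to DMAP, toluene, 80 °C, high dilution
Reagents that add atoms: none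
Why: Yamaguchi macrolactonisation activates the aromatic acid as a mixed anhydride, DMAP attacks the less hindered carbonyl and the lower 3-OH closes the 16-membered ring with retention at C3.

Step 24
Reactants: 35 pentadeca-O-benzyl macrolactone
Product: 36 CNP0601265.1
Conditions: H2 (1 atm), Pd(OH)2/C, THF/MeOH 1:1, rt; filtration under argon
Reagents that add atoms: none
Why: Hydrogenolysis removes all fifteen benzyl ethers, while the esters, the diaryl ether and the flavan C–O and C4–C8 bonds are stable under these mild conditions.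

Compound list
1 | (−)-epigallocatechin, (2R,3R) | O[C@@H]1Cc2c(O)cc(O)cc2O[C@@H]1c1cc(O)c(O)c(O)c1 | starting material
2 | (2R,3R)-5,7-bis(benzyloxy)-2-[3,4,5-tris(benzyloxy)phenyl]chroman-3-ol | O[C@@H]1Cc2c(OCc5ccccc5)cc(OCc5ccccc5)cc2O[C@@H]1c1cc(OCc5ccccc5)c(OCc5ccccc5)c(OCc5ccccc5)c1 | intermediate
3 | 3-O-TBS ether of 2, (2R,3R) | CC(C)(C)[Si](C)(C)O[C@@H]1Cc2c(OCc5ccccc5)cc(OCc5ccccc5)cc2O[C@@H]1c1cc(OCc5ccccc5)c(OCc5ccccc5)c(OCc5ccccc5)c1 | intermediate
4 | 8-bromo derivative of 3, (2R,3R) | CC(C)(C)[Si](C)(C)O[C@@H]1Cc2c(OCc5ccccc5)cc(OCc5ccccc5)c(Br)c2O[C@@H]1c1cc(OCc5ccccc5)c(OCc5ccccc5)c(OCc5ccccc5)c1 | intermediate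
5 | 8-lithio derivative of 3 | CC(C)(C)[Si](C)(C)O[C@@H]1Cc2c(OCc5ccccc5)cc(OCc5ccccc5)c([Li])c2O[C@@H]1c1cc(OCc5ccccc5)c(OCc5ccccc5)c(OCc5ccccc5)c1 | intermediate
6 | lithium trimethoxy(LU)borate | CC(C)(C)[Si](C)(C)O[C@@H]1Cc2c(OCc5ccccc5)cc(OCc5ccccc5)c([B-](OC)(OC)OC)c2O[C@@H]1c1cc(OCc5ccccc5)c(OCc5ccccc5)c(OCc5ccccc5)c1.[Li+] | intermediate
7 | LU–B(OH)2, 8-boronic acid of 3, (2R,3R) | CC(C)(C)[Si](C)(C)O[C@@H]1Cc2c(OCc5ccccc5)cc(OCc5ccccc5)c(B(O)O)c2O[C@@H]1c1cc(OCc5ccccc5)c(OCc5ccccc5)c(OCc5ccccc5)c1 | intermediate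
8 | phloroglucinol | Oc1cc(O)cc(O)c1 | starting material
9 | ethyl propiolate | CCOC(=O)C#C | starting material
10 | 5,7-dihydroxycoumarin | O=C1C=Cc2c(O)cc(O)cc2O1 | intermediate
11 | 5,7-bis(benzyloxy)coumarin | O=C1C=Cc2c(OCc5ccccc5)cc(OCc5ccccc5)cc2O1 | intermediate
12 | (4R)-5,7-bis(benzyloxy)-4-LU-chroman-2-one | O=C1C[C@@H](c2c(OCc5ccccc5)cc(OCc5ccccc5)c3C[C@@H](O[Si](C)(C)C(C)(C)C)[C@@H](c4cc(OCc5ccccc5)c(OCc5ccccc5)c(OCc5ccccc5)c4)Oc32)c2c(OCc5ccccc5)cc(OCc5ccccc5)cc2O1 | intermediate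
13 | (4R)-5,7-bis(benzyloxy)-4-LU-chroman-2-ol, C2 epimers | OC1C[C@@H](c2c(OCc5ccccc5)cc(OCc5ccccc5)c3C[C@@H](O[Si](C)(C)C(C)(C)C)[C@@H](c4cc(OCc5ccccc5)c(OCc5ccccc5)c(OCc5ccccc5)c4)Oc32)c2c(OCc5ccccc5)cc(OCc5ccccc5)cc2O1 | intermediate
14 | (4R)-5,7-bis(benzyloxy)-4-LU-4H-chromene | C1=C[C@@H](c2c(OCc5ccccc5)cc(OCc5ccccc5)c3C[C@@H](O[Si](C)(C)C(C)(C)C)[C@@H](c4cc(OCc5ccccc5)c(OCc5ccccc5)c(OCc5ccccc5)c4)Oc32)c2c(OCc5ccccc5)cc(OCc5ccccc5)cc2O1 | intermediate
15 | 2,3,4-trihydroxybenzaldehyde | O=Cc1ccc(O)c(O)c1O | starting material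
16 | 2,3,4-tris(benzyloxy)benzaldehyde | O=Cc1ccc(OCc2ccccc2)c(OCc2ccccc2)c1OCc1ccccc1 | intermediate
17 | 2,3,4-tris(benzyloxy)phenyl formate | O=COc1ccc(OCc2ccccc2)c(OCc2ccccc2)c1OCc1ccccc1 | intermediate
18 | 2,3,4-tris(benzyloxy)phenol | Oc1ccc(OCc2ccccc2)c(OCc2ccccc2)c1OCc1ccccc1 | intermediate
19 | 2,3,4-tris(benzyloxy)-6-iodophenol | Oc1c(I)cc(OCc2ccccc2)c(OCc2ccccc2)c1OCc1ccccc1 | intermediate
20 | 5-bromovanillin | COc1cc(C=O)cc(Br)c1O | starting material
21 | 3-bromo-4,5-dihydroxybenzaldehyde | O=Cc1cc(O)c(O)c(Br)c1 | intermediate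
22 | 3,4-bis(benzyloxy)-5-bromobenzaldehyde | O=Cc1cc(OCc2ccccc2)c(OCc2ccccc2)c(Br)c1 | intermediate
23 | 3,4-bis(benzyloxy)-5-bromobenzoic acid | OC(=O)c1cc(OCc2ccccc2)c(OCc2ccccc2)c(Br)c1 | intermediate
24 | 2-(trimethylsilyl)ethyl 3,4-bis(benzyloxy)-5-bromobenzoate | C[Si](C)(C)CCOC(=O)c1cc(OCc2ccccc2)c(OCc2ccccc2)c(Br)c1 | intermediate
25 | 2-(trimethylsilyl)ethyl 3,4-bis(benzyloxy)-5-boronobenzoate | C[Si](C)(C)CCOC(=O)c1cc(OCc2ccccc2)c(OCc2ccccc2)c(B(O)O)c1 | intermediate
26 | 2-(trimethylsilyl)ethyl 3,4-bis(benzyloxy)-5-[2,3,4-tris(benzyloxy)-6-iodophenoxy]benzoate (ArBG–I) | Ic1cc(OCc5ccccc5)c(OCc5ccccc5)c(OCc5ccccc5)c1Oc1cc(cc(OCc5ccccc5)c1OCc5ccccc5)C(=O)OCC[Si](C)(C)C | intermediate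
27 | ArBG–MgCl | Cl[Mg]c1cc(OCc5ccccc5)c(OCc5ccccc5)c(OCc5ccccc5)c1Oc1cc(cc(OCc5ccccc5)c1OCc5ccccc5)C(=O)OCC[Si](C)(C)C | intermediate
28 | ArBG–ZnBr | Br[Zn]c1cc(OCc5ccccc5)c(OCc5ccccc5)c(OCc5ccccc5)c1Oc1cc(cc(OCc5ccccc5)c1OCc5ccccc5)C(=O)OCC[Si](C)(C)C | intermediate
29 | (2S,3R,4R)-2,3-epoxy-5,7-bis(benzyloxy)-4-LU-chroman, oxirane anti to the C4 aryl group | O6[C@@H]7[C@@H](c2c(OCc5ccccc5)cc(OCc5ccccc5)c3C[C@@H](O[Si](C)(C)C(C)(C)C)[C@@H](c4cc(OCc5ccccc5)c(OCc5ccccc5)c(OCc5ccccc5)c4)Oc32)c8c(OCc5ccccc5)cc(OCc5ccccc5)cc8O[C@H]67 | intermediate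
30 | (2R,3R,4R)-5,7-bis(benzyloxy)-2-ArBG-4-LU-chroman-3-ol (2,3-cis, 3,4-trans) | O[C@@H]1[C@@H](c2c(OCc5ccccc5)cc(OCc5ccccc5)c3C[C@@H](O[Si](C)(C)C(C)(C)C)[C@@H](c4cc(OCc5ccccc5)c(OCc5ccccc5)c(OCc5ccccc5)c4)Oc32)c2c(OCc5ccccc5)cc(OCc5ccccc5)cc2O[C@@H]1c1cc(OCc5ccccc5)c(OCc5ccccc5)c(OCc5ccccc5)c1Oc1cc(cc(OCc5ccccc5)c1OCc5ccccc5)C(=O)OCC[Si](C)(C)C | intermediate
31 | 3,4,5-tris(benzyloxy)benzoic acid | OC(=O)c1cc(OCc2ccccc2)c(OCc2ccccc2)c(OCc2ccccc2)c1 | starting material
32 | 3-O-[3,4,5-tris(benzyloxy)benzoyl] ester of 30 | O=C(O[C@@H]1[C@@H](c2c(OCc5ccccc5)cc(OCc5ccccc5)c3C[C@@H](O[Si](C)(C)C(C)(C)C)[C@@H](c4cc(OCc5ccccc5)c(OCc5ccccc5)c(OCc5ccccc5)c4)Oc32)c2c(OCc5ccccc5)cc(OCc5ccccc5)cc2O[C@@H]1c1cc(OCc5ccccc5)c(OCc5ccccc5)c(OCc5ccccc5)c1Oc1cc(cc(OCc5ccccc5)c1OCc5ccccc5)C(=O)OCC[Si](C)(C)C)c1cc(OCc5ccccc5)c(OCc5ccccc5)c(OCc5ccccc5)c1 | intermediate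
33 | seco acid: 32 with lower 3-OH and bridging-gallate CO2H free | O=C(O[C@@H]1[C@@H](c2c(OCc5ccccc5)cc(OCc5ccccc5)c3C[C@@H](O)[C@@H](c4cc(OCc5ccccc5)c(OCc5ccccc5)c(OCc5ccccc5)c4)Oc32)c2c(OCc5ccccc5)cc(OCc5ccccc5)cc2O[C@@H]1c1cc(OCc5ccccc5)c(OCc5ccccc5)c(OCc5ccccc5)c1Oc1cc(cc(OCc5ccccc5)c1OCc5ccccc5)C(=O)O)c1cc(OCc5ccccc5)c(OCc5ccccc5)c(OCc5ccccc5)c1 | intermediate
34 | mixed anhydride of 33 with 2,4,6-trichlorobenzoic acid | O=C(O[C@@H]1[C@@H](c2c(OCc5ccccc5)cc(OCc5ccccc5)c3C[C@@H](O)[C@@H](c4cc(OCc5ccccc5)c(OCc5ccccc5)c(OCc5ccccc5)c4)Oc32)c2c(OCc5ccccc5)cc(OCc5ccccc5)cc2O[C@@H]1c1cc(OCc5ccccc5)c(OCc5ccccc5)c(OCc5ccccc5)c1Oc1cc(cc(OCc5ccccc5)c1OCc5ccccc5)C(=O)OC(=O)c1c(Cl)cc(Cl)cc1Cl)c1cc(OCc5ccccc5)c(OCc5ccccc5)c(OCc5ccccc5)c1 | intermediate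
35 | pentadeca-O-benzyl ether of the target (macrolactone) | O=C(O[C@@H]1[C@@H]2c3c(OCc5ccccc5)cc(OCc5ccccc5)cc3O[C@@H]1c1cc(OCc5ccccc5)c(OCc5ccccc5)c(OCc5ccccc5)c1Oc1cc(cc(OCc5ccccc5)c1OCc5ccccc5)C(=O)O[C@@H]1Cc3c(OCc5ccccc5)cc(OCc5ccccc5)c2c3O[C@@H]1c1cc(OCc5ccccc5)c(OCc5ccccc5)c(OCc5ccccc5)c1)c1cc(OCc5ccccc5)c(OCc5ccccc5)c(OCc5ccccc5)c1 | intermediate
36 | CNP0601265.1 | O=C(O[C@@H]1[C@@H]2c3c(O)cc(O)cc3O[C@@H]1c1cc(O)c(O)c(O)c1Oc1cc(cc(O)c1O)C(=O)O[C@@H]1Cc3c(O)cc(O)c2c3O[C@@H]1c1cc(O)c(O)c(O)c1)c1cc(O)c(O)c(O)c1 | target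

Total step count: 24
Longest linear sequence: 12 steps (20 → 36 through steps 13–24; equally 1 → 36 through steps 1–4, 7–9 and 20–24)

Steps most likely to fail

1. Step 20. The oxirane may ionise and collapse (hydride shift to the chroman-3-one, or capture by bromide) before the aryl group is transferred, or the aryl group may enter without facial bias.

2. Step 7. Transmetalation and insertion of the doubly ortho-substituted aryl group may be slow, protodeboronation may win, and catalyst control may be mismatched with the chiral boronic acid. The fallback sets out from 4 and returns at 12. Bromide 4 is lithiated (n-BuLi, THF, −78 °C) and formylated with DMF to the 8-carbaldehyde F1. Knoevenagel condensation with Meldrum's acid (piperidinium acetate, rt) gives the alkylidene Meldrum's acid F2. Purchased 3,5-bis(benzyloxy)phenol is then added under Yb(OTf)3 catalysis (MeNO2, 80–100 °C) in a Friedel–Crafts conjugate addition, followed by lactonisation with loss of acetone and CO2. This forms the same C4–aryl bond by an electrophilic aromatic substitution that tolerates four ortho substituents. No facial control is expected, so 12 is separated by chromatography from its diastereomer, the (4S)-epimer F3.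

3. Step 23. Ring closure may give way to oligomerisation, because the activated aromatic acid and the hindered axial lower 3-OH may not reach each other while the bulky 3-O-galloyl group is in place. The fallback changes the order of events, sets out from 30 and returns at 35. Alcohol 30 is treated with TBAF (THF, 0 °C → rt) to give the diol acid F4. Shiina macrolactonisation (2-methyl-6-nitrobenzoic anhydride, DMAP, CH2Cl2, high dilution) closes the 16-membered ring at the lower 3-OH to give the macrocyclic alcohol F5; closure at the upper 3-OH would need a strained 9-membered ring. Steglich esterification of F5 with 31 (EDC·HCl, DMAP, CH2Cl2) then gives 35.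

Further compounds
F1 | step 7 | 8-formyl derivative of 3 (LU–CHO) | CC(C)(C)[Si](C)(C)O[C@@H]1Cc2c(OCc5ccccc5)cc(OCc5ccccc5)c(C=O)c2O[C@@H]1c1cc(OCc5ccccc5)c(OCc5ccccc5)c(OCc5ccccc5)c1
F2 | step 7 | 5-(LU-methylidene)-2,2-dimethyl-1,3-dioxane-4,6-dione | CC(C)(C)[Si](C)(C)O[C@@H]1Cc2c(OCc5ccccc5)cc(OCc5ccccc5)c(C=C3C(=O)OC(C)(C)OC3=O)c2O[C@@H]1c1cc(OCc5ccccc5)c(OCc5ccccc5)c(OCc5ccccc5)c1
F3 | step 7 | (4S)-5,7-bis(benzyloxy)-4-LU-chroman-2-one (C4 epimer of 12) | O=C1C[C@H](c2c(OCc5ccccc5)cc(OCc5ccccc5)c3C[C@@H](O[Si](C)(C)C(C)(C)C)[C@@H](c4cc(OCc5ccccc5)c(OCc5ccccc5)c(OCc5ccccc5)c4)Oc32)c2c(OCc5ccccc5)cc(OCc5ccccc5)cc2O1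
F4 | step 23 | diol acid: 30 with lower 3-OH and bridging-gallate CO2H free | O[C@@H]1[C@@H](c2c(OCc5ccccc5)cc(OCc5ccccc5)c3C[C@@H](O)[C@@H](c4cc(OCc5ccccc5)c(OCc5ccccc5)c(OCc5ccccc5)c4)Oc32)c2c(OCc5ccccc5)cc(OCc5ccccc5)cc2O[C@@H]1c1cc(OCc5ccccc5)c(OCc5ccccc5)c(OCc5ccccc5)c1Oc1cc(cc(OCc5ccccc5)c1OCc5ccccc5)C(=O)O
F5 | step 23 | macrolactone with free upper 3-OH (35 without the 3-O-galloyl group) | O[C@@H]1[C@@H]2c3c(OCc5ccccc5)cc(OCc5ccccc5)cc3O[C@@H]1c1cc(OCc5ccccc5)c(OCc5ccccc5)c(OCc5ccccc5)c1Oc1cc(cc(OCc5ccccc5)c1OCc5ccccc5)C(=O)O[C@@H]1Cc3c(OCc5ccccc5)cc(OCc5ccccc5)c2c3O[C@@H]1c1cc(OCc5ccccc5)c(OCc5ccccc5)c(OCc5ccccc5)c1
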